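Ring B is disconnected across C3'–C4' and C5'–C6' into a four-carbon diene and a two-carbon ynone. The route exploits the oxygen pattern of ring B: ether oxygen at C1', hydroxyl at the adjacent C2', and hydroxyl at C5' para to C2'. One Diels–Alder/aromatisation sequence closes ring B with the diaryl ether and the C2' hydroxyl in place and an acetyl group at C5' as a masked hydroxyl. The precursor is a 1-dimethylamino-3-silyloxybutadiene carrying ring A as a 2-(2-bromo-4-methoxyphenoxy) group; the ring A C2 bromine is bought with the starting phenol, so the last five bromines all enter ortho to free hydroxyls.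

Key step: step 4

Remark: ring B is the hydroquinone ring, numbered from its ether carbon C1' to C6'; ring A is the phenoxy ring, numbered from its ether carbon C1. The target has no stereocentre; the only stereo element on the way is the C1=C2 geometry of 5, 6 and 7. Hydroquinones 13, 14 and 15 are assumed to be handled under argon, with a dilute aqueous Na2S2O4 wash in the work-up to return any quinone to the hydroquinone.

Step 1
Reactants: 1 2-bromo-4-methoxyphenol; 2 chloroacetone
Product: 3 1-(2-bromo-4-methoxyphenoxy)propan-2-one
Conditions: K2CO3 (1.5 equiv), KI (0.1 equiv), acetone, reflux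
Reagents that add atoms: none
Why: Williamson ether synthesis in which the phenoxide displaces chloride from the activated α-chloroketone (iodide assists), while the aryl bromide and the methyl ether are inert.

Step 2
Reactants: 3 1-(2-bromo-4-methoxyphenoxy)propan-2-one; 4 N,N-dimethylformamide dimethyl acetal
Product: 5 (Z)-3-(2-bromo-4-methoxyphenoxy)-4-(dimethylamino)but-3-en-2-one
Conditions: 4 (2 equiv), PhMe, 100 °C, MeOH distilled off
Reagents that add atoms: none
Why: Amide acetal condensation with an active methylene, which should take place at the more acidic oxygen-flanked CH2 of the aryloxyacetone and give the push–pull enaminone with the amino group anti to the acetyl group (Z by the priority rules).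

Step 3
Reactants: 5 (Z)-3-(2-bromo-4-methoxyphenoxy)-4-(dimethylamino)but-3-en-2-one
Product: 7 (1Z)-2-(2-bromo-4-methoxyphenoxy)-3-(tert-butyldimethylsilyloxy)-N,N-dimethylbuta-1,3-dien-1-amine, via potassium dienolate 6 (not isolated)
Conditions: KN(SiMe3)2 (1.05 equiv), THF, −78 °C; TBSCl, −78 °C → rt; filtered under Ar, used crude
Reagents that add atoms: tert-butyldimethylsilyl chloride (TBSCl), CC(C)(C)[Si](C)(C)Cl
Why: Deprotonation of the only enolisable position (the acetyl methyl) of the vinylogous amide and O-silylation of the cross-conjugated enolate is the standard preparation of 1-amino-3-siloxybutadienes, and the C1=C2 geometry of 5 is carried over.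

Step 4
Reactants: 7 (1Z)-2-(2-bromo-4-methoxyphenoxy)-3-(tert-butyldimethylsilyloxy)-N,N-dimethylbuta-1,3-dien-1-amine; 8 but-3-yn-2-one
Product: 11 1-[3-(2-bromo-4-methoxyphenoxy)-4-hydroxyphenyl]ethanone, via cyclohexa-1,4-diene cycloadduct 9 (not isolated), via aryl silyl ether 10 (not isolated)
Conditions: 8 (1.5 equiv), PhMe, 0 °C → rt; then HF (48% aq.), MeCN, 0 °C → rt
Reagents that add atoms: none
Why: This is a normal-electron-demand Diels–Alder benzannulation of an electron-rich 1-amino-3-siloxydiene with an acetylenic ketone, the known reaction type in which such dienes and ynones or ynoates give para-acylphenols after loss of the amine. The amino nitrogen and the siloxy oxygen both raise the electron density at the CH2 terminus of 7, so this carbon should attack the unsubstituted β-carbon of 8 (bond C3'–C4') and the amino-bearing carbon should then close onto the acyl-bearing carbon (bond C5'–C6') in an asynchronous [4+2] step. Ring B is closed as a carbocycle by this intermolecular [4+2] cycloaddition, four carbons coming from the diene and two from the alkyne. Acid then expels dimethylamine from cycloadduct 9 to aromatise the ring, which removes the only, transient and racemic, stereocentre at C6', and fluoride cleaves aryl silyl ether 10 to the C2' hydroxyl. The selectivity needed is regioselectivity, secured because the two reinforcing donors at C1 and C3 of the diene outweigh the weaker, opposing 2-aryloxy donor and because the amino group sits anti to C3, which keeps the s-cis conformer accessible; the acetyl group should therefore end up para to the new hydroxyl and meta to the ether oxygen.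

Step 5
Reactants: 11 1-[3-(2-bromo-4-methoxyphenoxy)-4-hydroxyphenyl]ethanone
Product: 13 2-(2-bromo-4-methoxyphenoxy)benzene-1,4-diol, via aryl acetate 12 (not isolated)
Conditions: H2O2 (30% aq., 1.3 equiv), NaOH (2.5 equiv), H2O/THF, 0 °C → rt, Ar; then HCl (1 M aq.)
Reagents that add atoms: hydrogen peroxide, OO
Why: Dakin oxidation, in which hydroperoxide adds to the ketone of the para-phenoxide, the electron-rich aryl group migrates to oxygen and the aryl acetate is saponified in the flask; para-hydroxyacetophenones are classical substrates and the aryl bromide and both ethers are inert.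

Step 6
Reactants: 13 2-(2-bromo-4-methoxyphenoxy)benzene-1,4-diol
Product: 14 2-(2-bromo-4-hydroxyphenoxy)benzene-1,4-diol
Conditions: BBr3 (4 equiv), CH2Cl2, −78 °C → rt; then H2O, 0 °C
Reagents that add atoms: none
Why: Boron tribromide demethylation of an aryl methyl ether, in which bromide attacks the methyl group of the O–B complex, whereas the diaryl ether offers no sp3 carbon for substitution and should stay intact.

Step 7
Reactants: 14 2-(2-bromo-4-hydroxyphenoxy)benzene-1,4-diol
Product: 15 2,3,5-tribromo-6-(2,3,5-tribromo-4-hydroxyphenoxy)benzene-1,4-diol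
Conditions: Br2 (5.1 equiv), AcOH, rt, dark
Reagents that add atoms: bromine, BrBr
Why: Electrophilic aromatic bromination directed by free phenolic hydroxyls, in which the five positions to be filled (C3', C4' and C6' of ring B, C3 and C5 of ring A) are exactly the five C–H positions ortho to a hydroxyl, while the remaining ring A C6–H is meta to its hydroxyl in a tribrominated ring, so substitution should stop at the hexabromide.

Compound list
1 | 2-bromo-4-methoxyphenol | COc1ccc(O)c(Br)c1 | starting material
2 | chloroacetone (1-chloropropan-2-one) | CC(=O)CCl | starting material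
3 | 1-(2-bromo-4-methoxyphenoxy)propan-2-one | CC(=O)COc1ccc(OC)cc1Br | intermediate
4 | N,N-dimethylformamide dimethyl acetal | COC(OC)N(C)C | starting material
5 | (Z)-3-(2-bromo-4-methoxyphenoxy)-4-(dimethylamino)but-3-en-2-one | CN(C)/C=C(Oc1ccc(OC)cc1Br)/C(C)=O | intermediate
6 | potassium (Z)-3-(2-bromo-4-methoxyphenoxy)-4-(dimethylamino)buta-1,3-dien-2-olate | [K+].CN(C)/C=C(Oc1ccc(OC)cc1Br)/C(=C)[O-] | intermediate (not isolated)
7 | (1Z)-2-(2-bromo-4-methoxyphenoxy)-3-(tert-butyldimethylsilyloxy)-N,N-dimethylbuta-1,3-dien-1-amine | CN(C)/C=C(Oc1ccc(OC)cc1Br)/C(=C)O[Si](C)(C)C(C)(C)C | intermediate (precursor of the key step)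
8 | but-3-yn-2-one | CC(=O)C#C | starting material
9 | 1-[5-(2-bromo-4-methoxyphenoxy)-4-(tert-butyldimethylsilyloxy)-6-(dimethylamino)cyclohexa-1,4-dien-1-yl]ethanone (racemic at C6) | CC(=O)C1=CCC(O[Si](C)(C)C(C)(C)C)=C(Oc2ccc(OC)cc2Br)C1N(C)C | intermediate (not isolated)
10 | 1-[3-(2-bromo-4-methoxyphenoxy)-4-(tert-butyldimethylsilyloxy)phenyl]ethanone | CC(=O)c1ccc(O[Si](C)(C)C(C)(C)C)c(Oc2ccc(OC)cc2Br)c1 | intermediate (not isolated)
11 | 1-[3-(2-bromo-4-methoxyphenoxy)-4-hydroxyphenyl]ethanone | CC(=O)c1ccc(O)c(Oc2ccc(OC)cc2Br)c1 | intermediate (product of the key step)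
12 | 3-(2-bromo-4-methoxyphenoxy)-4-hydroxyphenyl acetate | CC(=O)Oc1ccc(O)c(Oc2ccc(OC)cc2Br)c1 | intermediate (not isolated)
13 | 2-(2-bromo-4-methoxyphenoxy)benzene-1,4-diol | Oc1ccc(O)c(Oc2ccc(OC)cc2Br)c1 | intermediate
14 | 2-(2-bromo-4-hydroxyphenoxy)benzene-1,4-diol | Oc1ccc(O)c(Oc2ccc(O)cc2Br)c1 | intermediate
15 | 2,3,5-tribromo-6-(2,3,5-tribromo-4-hydroxyphenoxy)benzene-1,4-diol | Oc1c(Br)cc(Oc2c(O)c(Br)c(Br)c(O)c2Br)c(Br)c1Br | target

Total step count: 7. Longest linear sequence: 7 steps (1 to 15).

Steps most likely to fail

Step 4. The diene terminus may add to the ynone in a stepwise conjugate fashion and stop at an open-chain adduct, or the crowded, hydrolytically sensitive diene may decompose before it cycloadds, so that ring B is not closed. The fallback builds the diaryl ether by substitution instead of cycloaddition; it sets out from 1 and returns at 14. Phenol 1 and commercial 2-fluoro-4-methoxybenzaldehyde (COc1ccc(C=O)c(F)c1) should undergo nucleophilic aromatic substitution (K2CO3, DMF, 120 °C), the formyl group activating the ortho fluorine, to give 2-(2-bromo-4-methoxyphenoxy)-4-methoxybenzaldehyde F1. Baeyer–Villiger oxidation of this electron-rich aldehyde with mCPBA in CH2Cl2 should give 2-(2-bromo-4-methoxyphenoxy)-4-methoxyphenyl formate F2, which is methanolysed (K2CO3, MeOH) to 2-(2-bromo-4-methoxyphenoxy)-4-methoxyphenol F3. BBr3 under the conditions of step 6 then cleaves both methyl ethers and gives 14.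

Step 7. Oxidation of the ring B hydroquinone by bromine may compete with substitution, and substitution at the crowded C6' position may lag while ring A is brominated in the same flask, which would leave partly brominated and quinoid material that is hard to separate. The fallback divides the five brominations into two stages around the demethylation; it sets out from 13 and returns at 15. With ring A still a methyl ether, Br2 (3 equiv, AcOH, rt) should brominate the far more reactive hydroquinone ring to 2,3,5-tribromo-6-(2-bromo-4-methoxyphenoxy)benzene-1,4-diol F4. Any bromine that strays onto ring A at this stage enters ortho to the methoxy group, at C3 or C5, where the target carries bromine anyway. BBr3 then gives 2,3,5-tribromo-6-(2-bromo-4-hydroxyphenoxy)benzene-1,4-diol F5, and Br2 (2 equiv, AcOH) fills the two positions ortho to the freed ring A hydroxyl to give 15.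

Step 5. Addition of hydroperoxide to the ketone may be slow, and the electron-rich hydroquinone may be oxidised further by alkaline peroxide. The fallback keeps both ring B oxygens masked until the demethylation; it sets out from 11 and returns at 14. Methylation of 11 (MeI, K2CO3, acetone) should give 1-[3-(2-bromo-4-methoxyphenoxy)-4-methoxyphenyl]ethanone F6. Baeyer–Villiger oxidation with mCPBA (CH2Cl2, NaHCO3), with migration of the para-methoxyaryl group, should give 3-(2-bromo-4-methoxyphenoxy)-4-methoxyphenyl acetate F7, and methanolysis (K2CO3, MeOH) gives 3-(2-bromo-4-methoxyphenoxy)-4-methoxyphenol F8. BBr3 under the conditions of step 6 cleaves both methyl ethers and gives 14.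

Further compounds
F1 | step 4 | 2-(2-bromo-4-methoxyphenoxy)-4-methoxybenzaldehyde | COc1ccc(C=O)c(Oc2ccc(OC)cc2Br)c1
F2 | step 4 | 2-(2-bromo-4-methoxyphenoxy)-4-methoxyphenyl formate | COc1ccc(OC=O)c(Oc2ccc(OC)cc2Br)c1
F3 | step 4 | 2-(2-bromo-4-methoxyphenoxy)-4-methoxyphenol | COc1ccc(O)c(Oc2ccc(OC)cc2Br)c1
F4 | step 7 | 2,3,5-tribromo-6-(2-bromo-4-methoxyphenoxy)benzene-1,4-diol | COc1ccc(Oc2c(O)c(Br)c(Br)c(O)c2Br)c(Br)c1
F5 | step 7 | 2,3,5-tribromo-6-(2-bromo-4-hydroxyphenoxy)benzene-1,4-diol | Oc1ccc(Oc2c(O)c(Br)c(Br)c(O)c2Br)c(Br)c1
F6 | step 5 | 1-[3-(2-bromo-4-methoxyphenoxy)-4-methoxyphenyl]ethanone | CC(=O)c1ccc(OC)c(Oc2ccc(OC)cc2Br)c1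
F7 | step 5 | 3-(2-bromo-4-methoxyphenoxy)-4-methoxyphenyl acetate | CC(=O)Oc1ccc(OC)c(Oc2ccc(OC)cc2Br)c1
F8 | step 5 | 3-(2-bromo-4-methoxyphenoxy)-4-methoxyphenol | Oc1ccc(OC)c(Oc2ccc(OC)cc2Br)c1
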